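**Plan**

1. Numbering: C1 and C5 are the bridgeheads, C2–C4 the trione bridge, C6–C8 the other bridge, C9 the bridging ketone; exo means the face of ring B turned away from the C2–C4 bridge. The retrosynthesis cuts, in order: the C3–aroyl bond, the sp3–sp2 bond of the C7 side chain (then C7=CH2 back to a C7 ketone), the C1–prenyl bond, the C2 oxygen, then C1–C8 (ring B), and last the two C–C bonds at C5.
2. Enabling feature: C5 carries geranyl and sits between the oxygenated carbons C4 and C9. Ring A (C1–C2–C3–C4–C5–C9) can therefore be built as a locally symmetric 6,6-dialkyl-1,5-dimethoxycyclohexa-1,4-diene, whose enol ether arms C9=C1 and C4=C3 remain diastereotopic until C8 bonds to C1.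
3. Forward order: ring A by Birch reduction of 1,3-dimethoxybenzene and two alkylations at the future C5; ring B by epoxide-opening cyclisation; then C2 oxidation, C1 prenylation, C7–O to C7=CH2 to endo-geranyl, C3 aroylation, global deprotection.
4. Stereochemistry: the (R)-epoxide from Sharpless epoxidation of prenol dictates C1 and C5 in the cyclisation; C7 is erased and reset by exo-face hydroboration; the E-olefins come from geranyl bromide and a syn-carboalumination.

Key step: step 6

Remark: the target is drawn as its C4-enol/C2-keto tautomer (1S,5S,7S); the final product is expected as the equilibrating enol tautomers of the 3-aroyl-2,4-dione, which are one compound.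

**Step 1**
Reactants: 1 1,3-dimethoxybenzene
Product: 2 1,5-dimethoxycyclohexa-1,4-diene
Conditions: Li, NH3(l), t-BuOH, THF, −78 °C; NH4Cl
Reagents that add atoms: none
Why: Birch reduction, in which the two methoxy groups steer protonation to the carbon between them and to the para-related carbon, so both oxygens stay on sp2 carbons of an unconjugated 1,4-diene.

**Step 2**
Reactants: 2 1,5-dimethoxycyclohexa-1,4-diene; 3 geranyl bromide
Product: 4 6-geranyl-1,5-dimethoxycyclohexa-1,4-diene
Conditions: t-BuLi, THF, −78 °C; then 3, −78 → 0 °C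
Reagents that add atoms: none
Why: Metallation–alkylation of a Birch diene: the CH2 flanked by the two methoxy-bearing carbons is deprotonated (pentadienyl anion with the charge kept off the oxygenated carbons, lithium held by both OMe groups) and is alkylated at its central carbon by the allylic bromide in an SN2 reaction that keeps the E-olefin.

**Step 3**
Reactants: 5 3-methylbut-2-en-1-ol
Product: 6 [(2R)-3,3-dimethyloxiran-2-yl]methanol
Conditions: Ti(OiPr)4 (cat.), D-(−)-diisopropyl tartrate (cat.), t-BuOOH, 4 Å molecular sieves, CH2Cl2, −20 °C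
Reagents that add atoms: tert-butyl hydroperoxide, CC(C)(C)OO
Why: Sharpless asymmetric epoxidation, in which the titanium/D-(−)-tartrate complex delivers oxygen to the olefin face that gives the (2R)-epoxide (the mirror image of the L-(+)-tartrate outcome), the only source of absolute configuration in the route.

**Step 4**
Reactants: 6 [(2R)-3,3-dimethyloxiran-2-yl]methanol
Product: 7 [(2R)-3,3-dimethyloxiran-2-yl]methyl trifluoromethanesulfonate
Conditions: Tf2O, 2,6-lutidine, CH2Cl2, −78 °C; used at once
Reagents that add atoms: trifluoromethanesulfonic anhydride, O=S(=O)(OS(=O)(=O)C(F)(F)F)C(F)(F)F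
Why: O-Sulfonylation of the primary alcohol gives an electrophile reactive enough to alkylate a hindered carbanion at −78 °C at the CH2 carbon without opening the epoxide, and the stereocentre is not touched.

**Step 5**
Reactants: 4 6-geranyl-1,5-dimethoxycyclohexa-1,4-diene; 7 [(2R)-3,3-dimethyloxiran-2-yl]methyl trifluoromethanesulfonate
Product: 8 6-{[(2R)-3,3-dimethyloxiran-2-yl]methyl}-6-geranyl-1,5-dimethoxycyclohexa-1,4-diene
Conditions: t-BuLi, THF, −78 → −40 °C; then 7, −78 °C
Reagents that add atoms: none
Why: A second metallation of the same doubly allylic carbon and SN2 alkylation by the primary triflate builds the quaternary future C5 (not yet stereogenic, since ring A is still locally symmetric); geranyl goes on first because a carbanion gamma to an epoxide would close to a cyclopropane if the order were reversed.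

**Step 6**
Reactants: 8 6-{[(2R)-3,3-dimethyloxiran-2-yl]methyl}-6-geranyl-1,5-dimethoxycyclohexa-1,4-diene
Product: 10 (1S,5S,7R)-7-exo-(tert-butyldimethylsilyloxy)-5-geranyl-4-methoxy-8,8-dimethylbicyclo[3.3.1]non-3-en-9-one, via O-methyl oxocarbenium triflate 9 (not isolated)
Conditions: TBSOTf, 2,6-lutidine, CH2Cl2, −78 → −40 °C; aq. NaHCO3
Reagents that add atoms: tert-butyldimethylsilyl trifluoromethanesulfonate, CC(C)(C)[Si](C)(C)OS(=O)(=O)C(F)(F)F
Why: The silyl triflate silylates the epoxide oxygen, the C8–O bond ionises at the tertiary carbon, and C1 (the beta carbon of one methyl enol ether) bonds to C8 anti to the departing oxygen; the resulting C9 O-methyl oxocarbenium 9 is demethylated by triflate (the methyl triflate is taken up by 2,6-lutidine) to release the C9 ketone. The closest known reaction type is the Lewis-acid epoxide-initiated cation–olefin cyclisation terminated by an enol ether, which is established for 6,6-disubstituted 1,5-dimethoxycyclohexa-1,4-dienes carrying a chiral epoxide. Ring B (C1–C8–C7–C6–C5–C9) closes in a 6-endo mode at the epoxide through a chair transition state. C7 keeps the configuration of the (R)-epoxide because its C–O bond is never broken, and it decides the two new centres C1 and C5: only the arm that lets the C7–OSi bond lie equatorial (exo) in the chair while C8 is opened from the back can react, so one diastereotopic enol ether is selected. The step needs this group selection plus chemoselectivity over the geranyl olefins and over oxygen closure; these are secured by the much higher nucleophilicity of the enol ethers, the methyl caps on their oxygens, and the bulky silyl group that keeps the C7 oxygen from adding to C9. The hindered base removes adventitious acid that would hydrolyse the enol ethers.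

**Step 7**
Reactants: 10 7-exo-(tert-butyldimethylsilyloxy)-5-geranyl-4-methoxy-8,8-dimethylbicyclo[3.3.1]non-3-en-9-one
Product: 11 7-exo-(tert-butyldimethylsilyloxy)-5-geranyl-4-methoxy-8,8-dimethylbicyclo[3.3.1]non-3-ene-2,9-dione
Conditions: PhI(OAc)2, t-BuOOH, K2CO3, EtOAc, −20 °C
Reagents that add atoms: tert-butyl hydroperoxide, CC(C)(C)OO
Why: Radical allylic oxidation with tert-butylperoxyl radicals: the C2–H is abstracted in preference to the geranyl allylic hydrogens because the allyl radical ends on the methoxy-bearing C4, and the C2 peroxide collapses (Kornblum–DeLaMare type) to the vinylogous ester.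

**Step 8**
Reactants: 11 7-exo-(tert-butyldimethylsilyloxy)-5-geranyl-4-methoxy-8,8-dimethylbicyclo[3.3.1]non-3-ene-2,9-dione
Product: 12 7-exo-(tert-butyldimethylsilyloxy)-5-geranyl-4-methoxy-8,8-dimethyl-3-(trimethylsilyl)bicyclo[3.3.1]non-3-ene-2,9-dione
Conditions: Li-TMP (lithium 2,2,6,6-tetramethylpiperidide), Me3SiCl (in situ), THF, −78 °C
Reagents that add atoms: chlorotrimethylsilane, C[Si](C)(C)Cl
Why: Directed vinylic lithiation with in situ silyl quench: the C3–H between the carbonyl and the methoxy group is the kinetically fastest site and is masked as C–SiMe3, so the next equivalent of base can act only at the bridgehead.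

**Step 9**
Reactants: 12 7-exo-(tert-butyldimethylsilyloxy)-5-geranyl-4-methoxy-8,8-dimethyl-3-(trimethylsilyl)bicyclo[3.3.1]non-3-ene-2,9-dione; 13 prenyl bromide
Product: 14 7-exo-(tert-butyldimethylsilyloxy)-5-geranyl-4-methoxy-8,8-dimethyl-1-prenyl-3-(trimethylsilyl)bicyclo[3.3.1]non-3-ene-2,9-dione
Conditions: Li-TMP (lithium 2,2,6,6-tetramethylpiperidide), THF, −78 °C; then 13, −78 → −20 °C
Reagents that add atoms: none
Why: Bridgehead lithiation–alkylation: C1–H, acidified by the flanking C2 and C9 carbonyls, is removed by the amide base and the bridgehead carbanion displaces bromide from the primary allylic carbon (SN2), with the configuration at C1 necessarily retained.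

**Step 10**
Reactants: 14 7-exo-(tert-butyldimethylsilyloxy)-5-geranyl-4-methoxy-8,8-dimethyl-1-prenyl-3-(trimethylsilyl)bicyclo[3.3.1]non-3-ene-2,9-dione
Product: 15 5-geranyl-7-exo-hydroxy-4-methoxy-8,8-dimethyl-1-prenylbicyclo[3.3.1]non-3-ene-2,9-dione
Conditions: Bu4NF, THF, rt → 45 °C
Reagents that add atoms: none
Why: Fluoride desilylation cleaves both the O–Si bond at C7 and the activated vinylic C–Si bond alpha to the C2 carbonyl (protodesilylation) in one operation without touching any stereocentre.

**Step 11**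
Reactants: 15 5-geranyl-7-exo-hydroxy-4-methoxy-8,8-dimethyl-1-prenylbicyclo[3.3.1]non-3-ene-2,9-dione
Product: 16 5-geranyl-4-methoxy-8,8-dimethyl-1-prenylbicyclo[3.3.1]non-3-ene-2,7,9-trione
Conditions: Dess–Martin periodinane, CH2Cl2, 0 °C → rt
Reagents that add atoms: none
Why: Dess–Martin oxidation of the hindered secondary alcohol under neutral conditions leaves the olefins alone and deliberately erases the C7 stereocentre.

**Step 12**
Reactants: 16 5-geranyl-4-methoxy-8,8-dimethyl-1-prenylbicyclo[3.3.1]non-3-ene-2,7,9-trione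
Product: 17 5-geranyl-4-methoxy-8,8-dimethyl-7-methylidene-1-prenylbicyclo[3.3.1]non-3-ene-2,9-dione
Conditions: Ph3PCH3Br, KOtBu, THF, 0 → 60 °C
Reagents that add atoms: methyltriphenylphosphonium bromide, C[P+](c1ccccc1)(c1ccccc1)c1ccccc1.[Br-]
Why: Wittig methylenation, selective for the C7 ketone because C9 is shielded by two quaternary bridgeheads and C2 is a poorly electrophilic vinylogous ester carbonyl.

**Step 13**
Reactants: 18 6-methylhept-5-en-2-one
Product: 20 6-methylhept-5-en-1-yne, via enol diethyl phosphate 19 (not isolated)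
Conditions: LiN(iPr)2, THF, −78 °C; ClP(O)(OEt)2, −78 °C → rt; then LiN(iPr)2, −78 °C → rt
Reagents that add atoms: none
Why: Methyl ketone to terminal alkyne conversion: the kinetic enolate of the methyl group is trapped on oxygen as the enol phosphate, and a second portion of amide base eliminates phosphate to give the alkyne.

**Step 14**
Reactants: 20 6-methylhept-5-en-1-yne
Product: 22 (1E)-1-iodo-2,6-dimethylhepta-1,5-diene, via alkenyldimethylalane 21 (not isolated)
Conditions: AlMe3, Cp2ZrCl2 (cat.), CH2Cl2, 0 °C → rt; then I2, THF, −30 → 0 °C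
Reagents that add atoms: trimethylaluminium, C[Al](C)C; iodine, II
Why: Negishi zirconium-catalysed carboalumination adds methyl and aluminium syn across the alkyne with aluminium at the terminus, and iodinolysis with retention fixes the E geometry of the trisubstituted olefin.

**Step 15**
Reactants: 17 5-geranyl-4-methoxy-8,8-dimethyl-7-methylidene-1-prenylbicyclo[3.3.1]non-3-ene-2,9-dione; 22 (1E)-1-iodo-2,6-dimethylhepta-1,5-diene
Product: 24 5-geranyl-7-endo-geranyl-4-methoxy-8,8-dimethyl-1-prenylbicyclo[3.3.1]non-3-ene-2,9-dione, via B-alkyl-9-BBN adduct 23 (not isolated)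
Conditions: 9-BBN, THF, rt → 40 °C; then 22, Pd(dppf)Cl2 (cat.), AsPh3, Cs2CO3, DMF/H2O, rt
Reagents that add atoms: none
Why: Hydroboration followed by B-alkyl Suzuki–Miyaura coupling: 9-BBN adds only to the 1,1-disubstituted olefin with boron on the terminal carbon and delivers hydrogen to C7 from the exo face (the endo face is covered by ring A), which sets C7 with its CH2 substituent endo as in the target; the palladium-catalysed coupling then joins the sp3 carbon to the vinyl iodide with retention of the E geometry.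

**Step 16**
Reactants: 25 3,4-dihydroxybenzoic acid
Product: 26 tert-butyldimethylsilyl 3,4-bis(tert-butyldimethylsilyloxy)benzoate
Conditions: TBSCl, imidazole, DMF, rt
Reagents that add atoms: tert-butyldimethylsilyl chloride, CC(C)(C)[Si](C)(C)Cl
Why: Exhaustive silylation converts both phenols into silyl ethers and the acid into its silyl ester.

**Step 17**
Reactants: 26 tert-butyldimethylsilyl 3,4-bis(tert-butyldimethylsilyloxy)benzoate
Product: 27 3,4-bis(tert-butyldimethylsilyloxy)benzoyl chloride
Conditions: (COCl)2, DMF (cat.), CH2Cl2, 0 °C → rt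
Reagents that add atoms: oxalyl chloride, ClC(=O)C(Cl)=O
Why: The Vilsmeier-type chloroiminium reagent converts a silyl ester directly into the acid chloride under neutral conditions that leave aryl silyl ethers intact.

**Step 18**
Reactants: 24 5-geranyl-7-endo-geranyl-4-methoxy-8,8-dimethyl-1-prenylbicyclo[3.3.1]non-3-ene-2,9-dione; 27 3,4-bis(tert-butyldimethylsilyloxy)benzoyl chloride
Product: 28 3-[3,4-bis(tert-butyldimethylsilyloxy)benzoyl]-5-geranyl-7-endo-geranyl-4-methoxy-8,8-dimethyl-1-prenylbicyclo[3.3.1]non-3-ene-2,9-dione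
Conditions: Li-TMP (lithium 2,2,6,6-tetramethylpiperidide), THF, −78 °C; then 27, −78 °C
Reagents that add atoms: none
Why: Vinylic lithiation of the vinylogous ester at C3 (the only remaining acidic C–H, between the carbonyl and the methoxy group) and C-acylation of the vinyllithium by the aroyl chloride.

**Step 19**
Reactants: 28 3-[3,4-bis(tert-butyldimethylsilyloxy)benzoyl]-5-geranyl-7-endo-geranyl-4-methoxy-8,8-dimethyl-1-prenylbicyclo[3.3.1]non-3-ene-2,9-dione
Product: 29 Oblongifolin D
Conditions: LiOH·H2O, degassed dioxane/H2O, 80 °C; then 1 M HCl, 0 °C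
Reagents that add atoms: lithium hydroxide, [Li+].[OH-]
Why: Basic hydrolysis: hydroxide displaces methoxide from the doubly activated C4 by addition–elimination and removes both aryl silyl groups by attack at silicon, while the trione is protected as its enolate until mild acidification, so no stereocentre or olefin is disturbed.

**Compound list**

1 | 1,3-dimethoxybenzene | COc1cccc(OC)c1 | starting material
2 | 1,5-dimethoxycyclohexa-1,4-diene | COC1=CCC=C(OC)C1 | intermediate
3 | geranyl bromide, (2E)-1-bromo-3,7-dimethylocta-2,6-diene | CC(C)=CCC/C(C)=C/CBr | starting material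
4 | 6-geranyl-1,5-dimethoxycyclohexa-1,4-diene | COC1=CCC=C(OC)C1C/C=C(\C)CCC=C(C)C | intermediate
5 | 3-methylbut-2-en-1-ol | CC(C)=CCO | starting material
6 | [(2R)-3,3-dimethyloxiran-2-yl]methanol | OC[C@H]1OC1(C)C | intermediate
7 | [(2R)-3,3-dimethyloxiran-2-yl]methyl trifluoromethanesulfonate | FC(F)(F)S(=O)(=O)OC[C@H]1OC1(C)C | intermediate
8 | 6-{[(2R)-3,3-dimethyloxiran-2-yl]methyl}-6-geranyl-1,5-dimethoxycyclohexa-1,4-diene | COC1=CCC=C(OC)C1(C/C=C(\C)CCC=C(C)C)C[C@H]2OC2(C)C | intermediate
9 | C9 O-methyl oxocarbenium triflate of the cyclised 7-exo-silyl ether (C1–C8 bond formed, C3=C4 enol ether intact) | CC(C)(C)[Si](C)(C)O[C@@H]1C[C@]2(C/C=C(\C)CCC=C(C)C)C(=[O+]C)[C@@H](CC=C2OC)C1(C)C.[O-]S(=O)(=O)C(F)(F)F | intermediate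
10 | (1S,5S,7R)-7-exo-(tert-butyldimethylsilyloxy)-5-geranyl-4-methoxy-8,8-dimethylbicyclo[3.3.1]non-3-en-9-one (C1–H) | CC(C)(C)[Si](C)(C)O[C@@H]1C[C@]2(C/C=C(\C)CCC=C(C)C)C(=O)[C@@H](CC=C2OC)C1(C)C | intermediate
11 | 7-exo-(tert-butyldimethylsilyloxy)-5-geranyl-4-methoxy-8,8-dimethylbicyclo[3.3.1]non-3-ene-2,9-dione (bridgeheads as in 10) | CC(C)(C)[Si](C)(C)O[C@@H]1C[C@]2(C/C=C(\C)CCC=C(C)C)C(=O)[C@@H](C(=O)C=C2OC)C1(C)C | intermediate
12 | 3-trimethylsilyl derivative of 11 | CC(C)(C)[Si](C)(C)O[C@@H]1C[C@]2(C/C=C(\C)CCC=C(C)C)C(=O)[C@@H](C(=O)C([Si](C)(C)C)=C2OC)C1(C)C | intermediate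
13 | prenyl bromide, 1-bromo-3-methylbut-2-ene | CC(C)=CCBr | starting material
14 | 7-exo-(tert-butyldimethylsilyloxy)-5-geranyl-4-methoxy-8,8-dimethyl-1-prenyl-3-(trimethylsilyl)bicyclo[3.3.1]non-3-ene-2,9-dione | CC(C)(C)[Si](C)(C)O[C@@H]1C[C@]2(C/C=C(\C)CCC=C(C)C)C(=O)[C@@](CC=C(C)C)(C(=O)C([Si](C)(C)C)=C2OC)C1(C)C | intermediate
15 | 5-geranyl-7-exo-hydroxy-4-methoxy-8,8-dimethyl-1-prenylbicyclo[3.3.1]non-3-ene-2,9-dione | O[C@@H]1C[C@]2(C/C=C(\C)CCC=C(C)C)C(=O)[C@@](CC=C(C)C)(C(=O)C=C2OC)C1(C)C | intermediate
16 | 5-geranyl-4-methoxy-8,8-dimethyl-1-prenylbicyclo[3.3.1]non-3-ene-2,7,9-trione | O=C1C[C@]2(C/C=C(\C)CCC=C(C)C)C(=O)[C@@](CC=C(C)C)(C(=O)C=C2OC)C1(C)C | intermediate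
17 | 5-geranyl-4-methoxy-8,8-dimethyl-7-methylidene-1-prenylbicyclo[3.3.1]non-3-ene-2,9-dione | C=C1C[C@]2(C/C=C(\C)CCC=C(C)C)C(=O)[C@@](CC=C(C)C)(C(=O)C=C2OC)C1(C)C | intermediate
18 | 6-methylhept-5-en-2-one | CC(=O)CCC=C(C)C | starting material
19 | diethyl 6-methylhepta-1,5-dien-2-yl phosphate | C=C(CCC=C(C)C)OP(=O)(OCC)OCC | intermediate
20 | 6-methylhept-5-en-1-yne | C#CCCC=C(C)C | intermediate
21 | [(1E)-2,6-dimethylhepta-1,5-dien-1-yl]dimethylalane | C[Al](C)/C=C(\C)CCC=C(C)C | intermediate
22 | (1E)-1-iodo-2,6-dimethylhepta-1,5-diene | I/C=C(\C)CCC=C(C)C | intermediate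
23 | 9-[(7-endo-bicyclic)methyl]-9-borabicyclo[3.3.1]nonane, the hydroboration adduct of 17 (boron on the exocyclic CH2, C7–H exo) | B1(C2CCCC1CCC2)C[C@H]3C[C@]4(C/C=C(\C)CCC=C(C)C)C(=O)[C@@](CC=C(C)C)(C(=O)C=C4OC)C3(C)C | intermediate
24 | 5-geranyl-7-endo-geranyl-4-methoxy-8,8-dimethyl-1-prenylbicyclo[3.3.1]non-3-ene-2,9-dione | CC(C)=CCC/C(C)=C/C[C@H]1C[C@]2(C/C=C(\C)CCC=C(C)C)C(=O)[C@@](CC=C(C)C)(C(=O)C=C2OC)C1(C)C | intermediate
25 | 3,4-dihydroxybenzoic acid | OC(=O)c1ccc(O)c(O)c1 | starting material
26 | tert-butyldimethylsilyl 3,4-bis(tert-butyldimethylsilyloxy)benzoate | CC(C)(C)[Si](C)(C)OC(=O)c1ccc(O[Si](C)(C)C(C)(C)C)c(O[Si](C)(C)C(C)(C)C)c1 | intermediate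
27 | 3,4-bis(tert-butyldimethylsilyloxy)benzoyl chloride | ClC(=O)c1ccc(O[Si](C)(C)C(C)(C)C)c(O[Si](C)(C)C(C)(C)C)c1 | intermediate
28 | 3-[3,4-bis(tert-butyldimethylsilyloxy)benzoyl]-5-geranyl-7-endo-geranyl-4-methoxy-8,8-dimethyl-1-prenylbicyclo[3.3.1]non-3-ene-2,9-dione | CC(C)=CCC/C(C)=C/C[C@H]1C[C@]2(C/C=C(\C)CCC=C(C)C)C(=O)[C@@](CC=C(C)C)(C(=O)C(C(=O)c3ccc(O[Si](C)(C)C(C)(C)C)c(O[Si](C)(C)C(C)(C)C)c3)=C2OC)C1(C)C | intermediate
29 | Oblongifolin D, (1S,5S,7S) in the C4-enol form | CC(C)=CCC/C(C)=C/C[C@H]1C[C@]2(C/C=C(\C)CCC=C(C)C)C(=O)[C@@](CC=C(C)C)(C(=O)C(C(=O)c3ccc(O)c(O)c3)=C2O)C1(C)C | target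

**Step count and risks**

Total step count: 19. Longest linear sequence: 13 steps (1, 2, 5, 6, 7, 8, 9, 10, 11, 12, 15, 18, 19).

Steps most likely to fail:

Step 6. After ionisation of the silylated epoxide, the cation may lose a proton from a C8 methyl group or be captured by the nearer geranyl olefin instead of an enol ether. The selection between the two enol ether arms may be incomplete. The C7 oxygen may add to the C9 oxocarbenium despite its silyl group. The fallback sets out from 8 and turns that last pathway into the plan. With catalytic Me3SiOTf and 2,6-lutidine in CH2Cl2 at −78 °C, the trimethylsilylated C7 oxygen is allowed to trap the oxocarbenium, which should give the caged mixed methyl ketal F1 (C7–O–C9 bridge, C9–OMe kept). Only the cyclisation product with the exo oxygen can close this cage, and C9 stays masked. Allylic oxidation of F1 under the conditions of step 7 should give the caged vinylogous ester F2. Me2BBr in CH2Cl2 at −78 °C then opens the ketal to the 7-exo-hydroxy-2,9-dione F3. Silylation with TBSOTf and 2,6-lutidine brings the material back to the route at 11.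

Step 9. The amide base may deprotonate elsewhere. The bridgehead organolithium, crowded by the C8 quaternary carbon, may also react with prenyl bromide by electron transfer or at its gamma carbon instead of by clean SN2 displacement. The fallback sets out from 12. Bridgehead lithiation as in step 9, followed by I2, should give the bridgehead iodide F4. Keck radical allylation (Bu3SnCH2CH=CH2, Et3B, air, benzene, rt) should give the C1-allyl compound F5, since a bridgehead radical needs no backside access. Cross-metathesis with 2-methyl-2-butene and the second-generation Hoveyda–Grubbs catalyst (CH2Cl2, 40 °C) then converts allyl into prenyl, the monosubstituted olefin reacting much faster than the trisubstituted geranyl olefins. This returns to the route at 14.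

Step 15. Hydroboration of the neopentyl-type exocyclic olefin may be slow enough for 9-BBN to begin reducing a carbonyl group. Hydride delivery to C7 may not be fully exo-selective. The beta-branched alkylborane may transmetallate slowly, so that protodeboronation and attack of the aqueous base on the vinylogous ester compete. The fallback sets out from 17. Hydroboration with 9-BBN followed by oxidation with NaBO3·4H2O should give the 7-endo-hydroxymethyl compound F6, a stage at which any C7 epimer can be removed by chromatography. Appel iodination (PPh3, I2, imidazole, CH2Cl2) should give the primary iodide F7. Zinc insertion (Zn, LiCl, THF) gives the alkylzinc iodide F8, which is coupled with 22 under base-free Negishi conditions (Pd(PPh3)4, THF, rt) to return to the route at 24.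

**Further compounds**

F1 | step 6 | caged mixed methyl ketal: 5-geranyl-4,9-dimethoxy-8,8-dimethylbicyclo[3.3.1]non-3-ene with an oxygen bridge from C7 (exo) to C9 | O1[C@@H]2C[C@]3(C/C=C(\C)CCC=C(C)C)[C@@]1(OC)[C@@H](CC=C3OC)C2(C)C
F2 | step 6 | caged vinylogous ester: the 2-oxo derivative of F1 | O1[C@@H]2C[C@]3(C/C=C(\C)CCC=C(C)C)[C@@]1(OC)[C@@H](C(=O)C=C3OC)C2(C)C
F3 | step 6 | 5-geranyl-7-exo-hydroxy-4-methoxy-8,8-dimethylbicyclo[3.3.1]non-3-ene-2,9-dione | O[C@@H]1C[C@]2(C/C=C(\C)CCC=C(C)C)C(=O)[C@@H](C(=O)C=C2OC)C1(C)C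
F4 | step 9 | 1-iodo-7-exo-(tert-butyldimethylsilyloxy)-5-geranyl-4-methoxy-8,8-dimethyl-3-(trimethylsilyl)bicyclo[3.3.1]non-3-ene-2,9-dione | CC(C)(C)[Si](C)(C)O[C@@H]1C[C@]2(C/C=C(\C)CCC=C(C)C)C(=O)[C@@](I)(C(=O)C([Si](C)(C)C)=C2OC)C1(C)C
F5 | step 9 | 1-allyl-7-exo-(tert-butyldimethylsilyloxy)-5-geranyl-4-methoxy-8,8-dimethyl-3-(trimethylsilyl)bicyclo[3.3.1]non-3-ene-2,9-dione | CC(C)(C)[Si](C)(C)O[C@@H]1C[C@]2(C/C=C(\C)CCC=C(C)C)C(=O)[C@@](CC=C)(C(=O)C([Si](C)(C)C)=C2OC)C1(C)C
F6 | step 15 | 5-geranyl-7-endo-(hydroxymethyl)-4-methoxy-8,8-dimethyl-1-prenylbicyclo[3.3.1]non-3-ene-2,9-dione | OC[C@H]1C[C@]2(C/C=C(\C)CCC=C(C)C)C(=O)[C@@](CC=C(C)C)(C(=O)C=C2OC)C1(C)C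
F7 | step 15 | 5-geranyl-7-endo-(iodomethyl)-4-methoxy-8,8-dimethyl-1-prenylbicyclo[3.3.1]non-3-ene-2,9-dione | IC[C@H]1C[C@]2(C/C=C(\C)CCC=C(C)C)C(=O)[C@@](CC=C(C)C)(C(=O)C=C2OC)C1(C)C
F8 | step 15 | alkylzinc iodide from F7 (zinc on the 7-endo CH2) | I[Zn]C[C@H]1C[C@]2(C/C=C(\C)CCC=C(C)C)C(=O)[C@@](CC=C(C)C)(C(=O)C=C2OC)C1(C)C
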